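Prostanoid numbering is used for the target: C1 is the ester carbon, C5=C6 and C7=C8 are the side-chain alkenes, C8–C12 form the ring (C9 ketone, C10 bromine-bearing carbon, C12 carbinol), and C13–C20 are the octenyl chain.

## Analysis of the target

The target (compound 14) has one ring, a cyclopent-2-enone (C8–C12) with the ketone at C9, bromine at C10 and hydrogen at C11. C8 carries an exocyclic C7=C8 double bond that continues through C5=C6 to the methyl ester, so the ring enone and the side-chain dienone are cross-conjugated through C9. C12 is a fully substituted carbinol (OH, the (Z)-oct-2-enyl chain, C8 and C11) and is the only stereocentre (R). No second stereocentre can relay chirality to it, so it has to be set by a catalyst or reagent in a C–C bond-forming event. Three alkene geometries must also be right (5E, 7E, 14Z); in the 7E isomer C6 points towards the crowded C12. The sensitive groups are the cross-conjugated dienone (acceptor positions C11, C7 and C5; light-induced 7E/7Z isomerisation), the α-bromo enone, the tertiary alcohol β to the C9 ketone, the skipped C14=C15 alkene and the ester. Two features guide the plan: the array C12(OH)–C8(=C7)–C9=O is formally the adduct of a C8 vinyl-metal of an enone to a C12 ketone, and C9 and C12 are 1,4-related oxygenated carbons joined by a cis C10=C11 bond, the pattern of an oxidatively opened furan with bromine on a former β-carbon. The classical order (ring first, aldol condensation at C8, halogenation last) is hard because it needs a separate asymmetric synthesis of a tertiary carbinol, gives 7E/7Z mixtures, and must brominate C10 in the presence of the C14=C15 alkene and the diene.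

## Retrosynthetic reasoning

**14 to 10 and 13 (key disconnection).** The bonds C6–C7 and C8–C12 are cut in one operation. This turns the ring into the acyclic, achiral bromo-enedione ynone 10 and splits off the C1–C6 chain as alkenylboronic acid 13. The cut is made at C8–C12 because it is the most hindered bond of the target, and opening it converts the quaternary carbinol into a prochiral ketone. In the forward sense the alkenyl group of 13 adds under rhodium catalysis syn across the C7≡C8 bond of 10, and the resulting C8–metal bond adds to the C12 ketone. One step therefore has to close the ring, set C12 under ligand control, set 7E through the syn addition, bring in 5E from 13, and join the two chains, with the bromine already in place and no protecting group.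

**10 to 8.** The C9 and C12 carbonyl groups with the cis C10=C11 bond between them are traced back to the furan ring of 8 (C9 and C12 are its α-carbons, C10–Br a β-carbon). Oxidative dearomatisation delivers both ketones at once. The ring origin guarantees the cis geometry that the ring closure in the key step requires, and the position of the bromine is fixed by the furan substitution pattern.

**8 to 7 to 5 and 2.** The C12–C13 bond is cut: the C5-metalated furan 6, formed from 5, is alkylated with the allylic bromide 2, which carries the 14Z alkene from alcohol 1. The silyl group of 5 and 7 protects the acetylenic position during the metalation and is removed afterwards to give 8.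

**5 to 3 and 4.** The C8–C9 bond is cut at the α-bromide of 3. A cross-coupling with alkyne 4 should be site-selective for the α-position and leaves the β-bromine that becomes C10–Br.

**13 to 11.** The C6–B bond comes from syn-hydroboration of the terminal alkyne of 11, which fixes the 5E geometry.

## Alternatives that were turned down

**Alternative 1: aldol condensation at C7=C8 (the textbook route).** The disconnection is the C7=C8 bond. In the forward key step the C8 enolate of (4S)-2-bromo-4-hydroxy-4-[(2Z)-oct-2-en-1-yl]cyclopent-2-en-1-one A1 (hydroxyl masked) adds to methyl (5E)-7-oxohept-5-enoate A2, and the aldol is then dehydrated. It was turned down for these reasons: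
- A1 contains the whole stereochemical problem, a tertiary carbinol in a ring with no handle, and needs its own multi-step asymmetric synthesis or a resolution.
- The free C12 alkoxide would open the ring by retro-aldol cleavage under enolisation conditions, so protection and deprotection are unavoidable.
- Dehydration has no element that controls 7E against 7Z.
- Bromination of C10 either precedes the base-mediated aldol (base-labile α-bromo enone) or follows it (competition from C14=C15 and the diene).
- The key step forms only one bond, and the sequence is linear and long.

**Alternative 2: Piancatelli rearrangement of a furylcarbinol.** The disconnection is C8–C12, with the ring arising from a furan. In the forward key step, acid-promoted ionisation of methyl (5E)-8-{3-bromo-5-[(2Z)-oct-2-en-1-yl]furan-2-yl}-8-hydroxyoct-5-enoate A3, hydration at the furan C5 and conrotatory 4π-electrocyclisation would give the trans-4-hydroxy-5-alkylcyclopentenone A4. It was turned down for these reasons: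
- The carbinol stereocentre of A3 is erased in the furfuryl cation, so C12 is formed racemic.
- C8 arrives sp3 and must afterwards be dehydrogenated across C7–C8 with control of geometry, which costs extra steps on a cross-conjugated, base-sensitive ketone.
- The hot aqueous acid needed for 5-alkylfurans threatens the skipped alkene and the allylic C5=C6 unit.

**Alternative 3: convergent addition at C12–C13.** The disconnection is the C12–C13 bond. In the forward key step an oct-2-enyl-metal reagent would add in a 1,2-fashion, enantioselectively, to the C12 carbonyl of methyl (5E,7E)-7-(3-bromo-2,5-dioxocyclopent-3-en-1-ylidene)hept-5-enoate A5. It was turned down for these reasons: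
- Allyl-type metal reagents react at their γ-carbon and would give the branched carbinol, not the linear 2-octenyl chain.
- The two carbonyl groups of A5 differ only by the side of the alkylidene and by the bromine, and the one that must react (C12) is the one shielded by C6.
- A5 has three conjugate-acceptor positions (C11, C7, C5) that compete with 1,2-addition.
- No enantioselective variant of such an addition can be argued from the structure.

Key step: step 7

Assumption: compounds 1, 3, 4 and 11 are taken as purchased. The sense of induction of the diene ligand in step 7 cannot be derived for this substrate from first principles; the enantiomer that delivers 14 is fixed from the sense that the first run shows at C12.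

## Route

Step 1
Reactants: 1 (2Z)-oct-2-en-1-ol
Product: 2 (2Z)-1-bromooct-2-ene
Conditions: CBr4, PPh3, CH2Cl2, 0 °C
Reagents that add atoms: tetrabromomethane, BrC(Br)(Br)Br
Why: Appel bromination of a primary allylic alcohol; SN2 displacement of the oxyphosphonium group at the unhindered CH2 should leave the Z-alkene untouched at 0 °C.

Step 2
Reactants: 3 2,3-dibromofuran; 4 ethynyl(trimethyl)silane
Product: 5 3-bromo-2-[(trimethylsilyl)ethynyl]furan
Conditions: Pd(PPh3)2Cl2 (2 mol%), CuI (4 mol%), Et3N, THF, 20–40 °C
Reagents that add atoms: none
Why: Sonogashira coupling; oxidative addition of zerovalent palladium should be faster at the C2–Br bond next to the ring oxygen than at C3–Br, so one equivalent of 4 should give the 2-alkynyl-3-bromofuran.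

Step 3
Reactants: 5 3-bromo-2-[(trimethylsilyl)ethynyl]furan; 2 (2Z)-1-bromooct-2-ene
Product: 7 3-bromo-5-[(2Z)-oct-2-en-1-yl]-2-[(trimethylsilyl)ethynyl]furan, via 5-lithiofuran 6 (not isolated)
Conditions: LDA, THF, −78 °C; then 2, −78 to 0 °C
Reagents that add atoms: none
Why: Deprotonation of the only α-hydrogen of the furan (C5) by the amide base gives 6, which should be alkylated by the primary allylic bromide in an SN2 reaction with the Z-alkene retained; the silyl group blocks the acetylenic position and the low temperature should suppress migration of the bromine.

Step 4
Reactants: 7 3-bromo-5-[(2Z)-oct-2-en-1-yl]-2-[(trimethylsilyl)ethynyl]furan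
Product: 8 3-bromo-2-ethynyl-5-[(2Z)-oct-2-en-1-yl]furan
Conditions: K2CO3 (cat.), MeOH, 0 to 20 °C
Reagents that add atoms: none
Why: Methanolysis of the C(sp)–Si bond under catalytic carbonate; the furan, the ring bromide and the skipped alkene should be inert to these conditions.

Step 5
Reactants: 8 3-bromo-2-ethynyl-5-[(2Z)-oct-2-en-1-yl]furan
Product: 10 (4E,8Z)-4-bromotetradeca-4,8-dien-1-yne-3,6-dione, via furan endoperoxide 9 (not isolated)
Conditions: O2, tetraphenylporphyrin (cat.), visible light, CH2Cl2, −78 °C; then Me2S, −78 to 0 °C; product used at once
Reagents that add atoms: dioxygen, O=O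
Why: Dearomatising (4+2) cycloaddition of singlet oxygen across the furan α-carbons gives endoperoxide 9, and its reduction by the sulfide opens it to the ene-dione; the cis arrangement of the two carbonyl groups about C10=C11 is inherited from the ring, and the furan diene should react far faster than the isolated Z-alkene does in an ene reaction.

Step 6
Reactants: 11 methyl hex-5-ynoate
Product: 13 [(1E)-6-methoxy-6-oxohex-1-en-1-yl]boronic acid, via catechol boronate 12 (not isolated)
Conditions: catecholborane, neat, 70 °C; then H2O, 20 °C
Reagents that add atoms: catecholborane, [BH]1Oc2ccccc2O1; water, O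
Why: Uncatalysed syn-hydroboration of the terminal alkyne places boron on the terminal carbon and fixes the E geometry; hydrolysis of the catechol ester 12 releases the boronic acid, and the methyl ester should be reduced far more slowly than the alkyne is hydroborated.

Step 7
Reactants: 10 (4E,8Z)-4-bromotetradeca-4,8-dien-1-yne-3,6-dione; 13 [(1E)-6-methoxy-6-oxohex-1-en-1-yl]boronic acid
Product: 14 methyl (5E,7E)-7-{(5R)-3-bromo-5-hydroxy-5-[(2Z)-oct-2-en-1-yl]-2-oxocyclopent-3-en-1-ylidene}hept-5-enoate (the target)
Conditions: [Rh(OH)(Ph-bod)]2 (3 mol%; Ph-bod = 2,5-diphenylbicyclo[2.2.2]octa-2,5-diene, its enantiomer chosen for the (R)-carbinol), 13 (1.3 equiv), 1,4-dioxane/H2O (20:1), 20 °C, dark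
Reagents that add atoms: none
Why: Rhodium-catalysed alkenylative cyclisation of an alkynone: transmetalation of 13 to the hydroxorhodium complex gives an alkenylrhodium species that adds syn across the terminal ynone (alkenyl to C7, rhodium to C8), the C8–Rh bond then adds to the C12 ketone, and hydrolysis of the rhodium alkoxide returns the hydroxo complex. The closest known reaction types are the rhodium-catalysed arylative cyclisation of alkyne-tethered ketones with arylboronic acids under chiral diene ligands and the cationic divalent-palladium cyclisation of ketone-tethered alkynoates, in which the α-carbon of the acetylenic carbonyl unit likewise closes a five-membered ring onto a ketone. The ring (C8–C12) closes by 5-exo-trig attack of the in-plane C8–Rh σ-bond on C12=O, which the cis C10=C11 bond holds next to the metal. The C12 stereocentre is set in this ketone insertion by the chiral diene on monovalent rhodium, which differentiates the faces of the prochiral ketone (C11 against C13). The C7=C8 geometry follows from syn-carbometalation and retention in the C–C bond formation, which place C6 cis to C12 (7E); 5E comes unchanged from 13 and 14Z from 10. The step needs alkyne insertion to run ahead of conjugate addition at C10=C11, which should hold because that alkene is trisubstituted and carries bromine at the α-position while the terminal ynone is the least hindered and most activated π-bond. It also needs ketone addition to run ahead of protonolysis or isomerisation of the alkenylrhodium species, which the proximity of the C12 carbonyl should secure. The C–Br bond should be inert to monovalent rhodium at 20 °C, and the base-free medium spares the C13 methylene and the bromo-enedione.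

## Compound list

1 | (2Z)-oct-2-en-1-ol | CCCCC/C=C\CO | starting material
2 | (2Z)-1-bromooct-2-ene | CCCCC/C=C\CBr | intermediate
3 | 2,3-dibromofuran | Brc1occc1Br | starting material
4 | ethynyl(trimethyl)silane | C#C[Si](C)(C)C | starting material
5 | 3-bromo-2-[(trimethylsilyl)ethynyl]furan | C[Si](C)(C)C#Cc1occc1Br | intermediate
6 | {4-bromo-5-[(trimethylsilyl)ethynyl]furan-2-yl}lithium (5-lithiofuran) | [Li]c1cc(Br)c(C#C[Si](C)(C)C)o1 | intermediate
7 | 3-bromo-5-[(2Z)-oct-2-en-1-yl]-2-[(trimethylsilyl)ethynyl]furan | CCCCC/C=C\Cc1cc(Br)c(C#C[Si](C)(C)C)o1 | intermediate
8 | 3-bromo-2-ethynyl-5-[(2Z)-oct-2-en-1-yl]furan | CCCCC/C=C\Cc1cc(Br)c(C#C)o1 | intermediate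
9 | 5-bromo-4-ethynyl-1-[(2Z)-oct-2-en-1-yl]-2,3,7-trioxabicyclo[2.2.1]hept-5-ene (furan endoperoxide, racemic) | C#CC12OOC(C/C=C\CCCCC)(O1)C=C2Br | intermediate
10 | (4E,8Z)-4-bromotetradeca-4,8-dien-1-yne-3,6-dione | CCCCC/C=C\CC(=O)/C=C(Br)\C(=O)C#C | intermediate
11 | methyl hex-5-ynoate | COC(=O)CCCC#C | starting material
12 | methyl (5E)-6-(1,3,2-benzodioxaborol-2-yl)hex-5-enoate (catechol boronate) | COC(=O)CCC/C=C/B1Oc2ccccc2O1 | intermediate
13 | [(1E)-6-methoxy-6-oxohex-1-en-1-yl]boronic acid | COC(=O)CCC/C=C/B(O)O | intermediate
14 | methyl (5E,7E)-7-{(5R)-3-bromo-5-hydroxy-5-[(2Z)-oct-2-en-1-yl]-2-oxocyclopent-3-en-1-ylidene}hept-5-enoate | CCCCC/C=C\C[C@@]1(O)C=C(Br)C(=O)/C1=C/C=C/CCCC(=O)OC | target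

## Step count and risk

Total step count: 7. Longest linear sequence: 5 steps (3 to 5 to 7 to 8 to 10 to 14; the branch from 1 is equally long, and 13 is made in one step).

**Step 7 (key step).** Several processes may defeat it:
- protonolysis of the C8–Rh bond before it inserts the C12 ketone, which would leave open-chain material;
- consumption of the terminal ynone through rhodium acetylide formation and oligomerisation;
- 1,4-migration of rhodium from C8 to C5;
- conjugate addition or addition–elimination at the bromo-enedione;
- loss of the 7E geometry through an oxygen-bound allenolate;
- insufficient facial discrimination at C12.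

**Step 5.** The bromine and the alkyne deactivate the furan, so the ene reaction of singlet oxygen at the skipped alkene may compete with the cycloaddition. Cis-to-trans isomerisation or nucleophilic attack on the bromo-enedione may also occur during reduction and work-up. The fallback sets out from 8 and comes back at 10. Anodic methoxylation of the furan (graphite anode, MeOH, Et4NOTs, constant current, −10 °C) selects by oxidation potential and should give 3-bromo-2-ethynyl-2,5-dimethoxy-5-[(2Z)-oct-2-en-1-yl]-2,5-dihydrofuran F1 as a storable mixture of diastereomers. Mild hydrolysis (aqueous AcOH/THF, 0 °C) just before step 7 would unveil 10 with the cis geometry fixed by the ring.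

**Step 3.** Bromine may migrate in the lithiated furan, 2 may be attacked at its γ-carbon (allylic transposition), or unreacted 6 may deprotonate the doubly activated CH2 of the product. The fallback sets out from 5 and comes back at 7, and it builds the Z-alkene by olefination instead of carrying it in an electrophile. The lithiated furan 6 would be opened onto oxirane (BF3·OEt2, THF, −78 °C) to give 2-{4-bromo-5-[(trimethylsilyl)ethynyl]furan-2-yl}ethan-1-ol F2. Dess–Martin oxidation would give {4-bromo-5-[(trimethylsilyl)ethynyl]furan-2-yl}acetaldehyde F3, used at once. Wittig reaction with the ylide from hexyl(triphenyl)phosphonium bromide and NaHMDS (THF, −78 °C) should give 7 with the Z-selectivity of a non-stabilised ylide.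

## Further compounds

F1 | step 5 | 3-bromo-2-ethynyl-2,5-dimethoxy-5-[(2Z)-oct-2-en-1-yl]-2,5-dihydrofuran (mixture of diastereomers) | C#CC1(OC)OC(OC)(C/C=C\CCCCC)C=C1Br
F2 | step 3 | 2-{4-bromo-5-[(trimethylsilyl)ethynyl]furan-2-yl}ethan-1-ol | OCCc1cc(Br)c(C#C[Si](C)(C)C)o1
F3 | step 3 | {4-bromo-5-[(trimethylsilyl)ethynyl]furan-2-yl}acetaldehyde | O=CCc1cc(Br)c(C#C[Si](C)(C)C)o1
A1 | alternative 1 | (4S)-2-bromo-4-hydroxy-4-[(2Z)-oct-2-en-1-yl]cyclopent-2-en-1-one | CCCCC/C=C\C[C@@]1(O)C=C(Br)C(=O)C1
A2 | alternative 1 | methyl (5E)-7-oxohept-5-enoate | COC(=O)CCC/C=C/C=O
A3 | alternative 2 | methyl (5E)-8-{3-bromo-5-[(2Z)-oct-2-en-1-yl]furan-2-yl}-8-hydroxyoct-5-enoate (racemic) | CCCCC/C=C\Cc1cc(Br)c(C(O)C/C=C/CCCC(=O)OC)o1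
A4 | alternative 2 | methyl (5E)-7-{3-bromo-5-hydroxy-5-[(2Z)-oct-2-en-1-yl]-2-oxocyclopent-3-en-1-yl}hept-5-enoate (racemic trans isomer, one enantiomer drawn) | CCCCC/C=C\C[C@@]1(O)C=C(Br)C(=O)[C@H]1C/C=C/CCCC(=O)OC
A5 | alternative 3 | methyl (5E,7E)-7-(3-bromo-2,5-dioxocyclopent-3-en-1-ylidene)hept-5-enoate | O=C1C=C(Br)C(=O)/C1=C/C=C/CCCC(=O)OC
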